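**Retrosynthetic overview**
1. Target 19 ⇒ dibenzyl-protected keto depside 18 (final global hydrogenolysis) ⇒ dithiolane-masked depside 17 (ketone unmasking).
2. Depside ester C(=O)–OAr bond of 17 ⇒ A-ring acid 12 + benzyl olivetolate 15 (free 4-OH; the 2-OH is chelated to the ester).
3. ArCH2–C(=O) bond of the A-ring ⇒ lateral dianion of 2-(benzyloxy)-4-methoxy-6-methylbenzoic acid 6 + hexanoyl Weinreb amide 7; the ketone is masked at once as a dithiolane so the activated acid cannot close to the isocoumarin.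
4. Ring formation: no ring of the target is built. Both benzene rings are bought (methyl everninate 1, olivetolic acid 13); the only ring made is the temporary 1,3-dithiolane (step 4), opened again in step 7.

Assumption: the target has no stereocentre or stereogenic double bond, so it is made as the achiral compound; 1, 2, 7, 11 and 13 are taken as catalogue chemicals.

**Step 1**
Reactants: 1 methyl 2-hydroxy-4-methoxy-6-methylbenzoate (methyl everninate); 2 benzyl bromide
Product: 4 methyl 2-(benzyloxy)-4-methoxy-6-methylbenzoate, via potassium phenolate 3 (not isolated)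
Conditions: BnBr, K2CO3, DMF, 60 °C
Reagents that add atoms: benzyl bromide (2), BrCc1ccccc1
Why: Williamson ether synthesis; hot carbonate in DMF breaks the salicylate hydrogen bond and the phenolate is O-benzylated by SN2.

**Step 2**
Reactants: 4 methyl 2-(benzyloxy)-4-methoxy-6-methylbenzoate
Product: 6 2-(benzyloxy)-4-methoxy-6-methylbenzoic acid, via potassium carboxylate 5 (not isolated)
Conditions: KOH, DMSO/H2O (4:1), 100 °C; then aq. HCl to pH 2
Reagents that add atoms: potassium hydroxide, [K+].[OH-]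
Why: Saponification of the di-ortho-substituted ester needs poorly solvated hydroxide in DMSO, and the benzyl and methyl aryl ethers are inert to base.

**Step 3**
Reactants: 6 2-(benzyloxy)-4-methoxy-6-methylbenzoic acid; 7 N-methoxy-N-methylhexanamide
Product: 10 2-(benzyloxy)-4-methoxy-6-(2-oxoheptyl)benzoic acid, via dilithio lateral dianion 8 (not isolated), via lithium hemiaminal adduct 9 (not isolated)
Conditions: LDA (2.4 equiv), THF, −78 → 0 °C; then 7, −78 → 0 °C; cold 1 M HCl
Reagents that add atoms: N-methoxy-N-methylhexanamide (7), CCCCCC(=O)N(C)OC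
Why: Carboxylate-directed lateral (benzylic) lithiation followed by Weinreb ketone synthesis; the chelated tetrahedral adduct stops over-addition and releases the ketone only on acid quench, and no stereocentre is formed.

**Step 4**
Reactants: 10 2-(benzyloxy)-4-methoxy-6-(2-oxoheptyl)benzoic acid; 11 ethane-1,2-dithiol
Product: 12 2-(benzyloxy)-4-methoxy-6-[(2-pentyl-1,3-dithiolan-2-yl)methyl]benzoic acid
Conditions: HSCH2CH2SH (1.5 equiv), BF3·OEt2 (0.3 equiv), CH2Cl2, 0 °C → rt
Reagents that add atoms: ethane-1,2-dithiol (11), SCCS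
Why: Lewis-acid-catalysed thioketalisation is fast at low temperature and masks the ketone, which would otherwise give the isocoumarin once the acid is activated; the hindered acid is not touched.

**Step 5**
Reactants: 13 olivetolic acid (2,4-dihydroxy-6-pentylbenzoic acid); 2 benzyl bromide
Product: 15 benzyl 2,4-dihydroxy-6-pentylbenzoate, via potassium olivetolate 14 (not isolated)
Conditions: BnBr (1.05 equiv), KHCO3, DMF, rt
Reagents that add atoms: benzyl bromide (2), BrCc1ccccc1
Why: Bicarbonate deprotonates only the carboxylic acid, so SN2 alkylation gives the benzyl ester and leaves both phenols free.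

**Step 6**
Reactants: 12 2-(benzyloxy)-4-methoxy-6-[(2-pentyl-1,3-dithiolan-2-yl)methyl]benzoic acid; 15 benzyl 2,4-dihydroxy-6-pentylbenzoate
Product: 17 benzyl 4-{[2-(benzyloxy)-4-methoxy-6-[(2-pentyl-1,3-dithiolan-2-yl)methyl]benzoyl]oxy}-2-hydroxy-6-pentylbenzoate, via mixed trifluoroacetic anhydride 16 (not isolated)
Conditions: (CF3CO)2O, dry toluene, rt, 3 h
Reagents that add atoms: none
Why: Trifluoroacetic-anhydride-mediated esterification (mixed anhydride/acylium of the electron-rich hindered acid) acylates the free 4-OH selectively, because the 2-OH is chelated to the benzyl ester and flanked by it.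

**Step 7**
Reactants: 17 benzyl 4-{[2-(benzyloxy)-4-methoxy-6-[(2-pentyl-1,3-dithiolan-2-yl)methyl]benzoyl]oxy}-2-hydroxy-6-pentylbenzoate
Product: 18 benzyl 4-{[2-(benzyloxy)-4-methoxy-6-(2-oxoheptyl)benzoyl]oxy}-2-hydroxy-6-pentylbenzoate
Conditions: MeI (excess), CaCO3, MeCN/H2O (4:1), 45 °C
Reagents that add atoms: water, O
Why: Alkylative hydrolysis of the dithiolane (S-methylation, then hydrolysis of the thionium ion) is neutral and non-oxidative, so the aryl ester, benzyl groups and electron-rich rings survive.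

**Step 8**
Reactants: 18 benzyl 4-{[2-(benzyloxy)-4-methoxy-6-(2-oxoheptyl)benzoyl]oxy}-2-hydroxy-6-pentylbenzoate
Product: 19 4-{[2-hydroxy-4-methoxy-6-(2-oxoheptyl)benzoyl]oxy}-2-hydroxy-6-pentylbenzoic acid (target)
Conditions: H2 (1 atm), 10% Pd/C, EtOAc, rt
Reagents that add atoms: none
Why: Catalytic hydrogenolysis removes the benzyl ester and benzyl ether together after chromatographic removal of sulfur residues, while the aliphatic ketone and depside ester are inert; the target has no stereocentre to set.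

**Compound list**
1 | methyl 2-hydroxy-4-methoxy-6-methylbenzoate (methyl everninate) | COC(=O)c1c(C)cc(OC)cc1O | starting material
2 | benzyl bromide | BrCc1ccccc1 | starting material
3 | potassium 5-methoxy-2-(methoxycarbonyl)-3-methylphenolate | COC(=O)c1c(C)cc(OC)cc1[O-].[K+] | intermediate
4 | methyl 2-(benzyloxy)-4-methoxy-6-methylbenzoate | COC(=O)c1c(C)cc(OC)cc1OCc1ccccc1 | intermediate
5 | potassium 2-(benzyloxy)-4-methoxy-6-methylbenzoate | Cc1cc(OC)cc(OCc2ccccc2)c1C(=O)[O-].[K+] | intermediate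
6 | 2-(benzyloxy)-4-methoxy-6-methylbenzoic acid | Cc1cc(OC)cc(OCc2ccccc2)c1C(=O)O | intermediate
7 | N-methoxy-N-methylhexanamide | CCCCCC(=O)N(C)OC | starting material
8 | lithium 2-(benzyloxy)-6-(lithiomethyl)-4-methoxybenzoate (lateral dianion) | [Li]Cc1cc(OC)cc(OCc2ccccc2)c1C(=O)O[Li] | intermediate
9 | dilithium salt of 2-(benzyloxy)-6-{2-hydroxy-2-[methoxy(methyl)amino]heptyl}-4-methoxybenzoic acid (tetrahedral Weinreb adduct) | CCCCCC(O[Li])(Cc1cc(OC)cc(OCc2ccccc2)c1C(=O)O[Li])N(C)OC | intermediate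
10 | 2-(benzyloxy)-4-methoxy-6-(2-oxoheptyl)benzoic acid | CCCCCC(=O)Cc1cc(OC)cc(OCc2ccccc2)c1C(=O)O | intermediate
11 | ethane-1,2-dithiol | SCCS | starting material
12 | 2-(benzyloxy)-4-methoxy-6-[(2-pentyl-1,3-dithiolan-2-yl)methyl]benzoic acid | CCCCCC1(Cc2cc(OC)cc(OCc3ccccc3)c2C(=O)O)SCCS1 | intermediate
13 | olivetolic acid (2,4-dihydroxy-6-pentylbenzoic acid) | CCCCCc1cc(O)cc(O)c1C(=O)O | starting material
14 | potassium 2,4-dihydroxy-6-pentylbenzoate | CCCCCc1cc(O)cc(O)c1C(=O)[O-].[K+] | intermediate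
15 | benzyl 2,4-dihydroxy-6-pentylbenzoate | CCCCCc1cc(O)cc(O)c1C(=O)OCc1ccccc1 | intermediate
16 | 2-(benzyloxy)-4-methoxy-6-[(2-pentyl-1,3-dithiolan-2-yl)methyl]benzoic trifluoroacetic anhydride | CCCCCC1(Cc2cc(OC)cc(OCc3ccccc3)c2C(=O)OC(=O)C(F)(F)F)SCCS1 | intermediate
17 | benzyl 4-{[2-(benzyloxy)-4-methoxy-6-[(2-pentyl-1,3-dithiolan-2-yl)methyl]benzoyl]oxy}-2-hydroxy-6-pentylbenzoate | CCCCCc1cc(OC(=O)c2c(CC3(CCCCC)SCCS3)cc(OC)cc2OCc2ccccc2)cc(O)c1C(=O)OCc1ccccc1 | intermediate
18 | benzyl 4-{[2-(benzyloxy)-4-methoxy-6-(2-oxoheptyl)benzoyl]oxy}-2-hydroxy-6-pentylbenzoate | CCCCCC(=O)Cc1cc(OC)cc(OCc2ccccc2)c1C(=O)Oc1cc(O)c(C(=O)OCc2ccccc2)c(CCCCC)c1 | intermediate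
19 | 4-{[2-hydroxy-4-methoxy-6-(2-oxoheptyl)benzoyl]oxy}-2-hydroxy-6-pentylbenzoic acid | CCCCCC(=O)Cc1cc(OC)cc(O)c1C(=O)Oc1cc(O)c(C(=O)O)c(CCCCC)c1 | target

**Totals**
Total step count: 8. Longest linear sequence: 7 steps (1 → 2 → 3 → 4 → 6 → 7 → 8); step 5 is the one-step side branch.

**Three steps most likely to fail, with fallbacks**

Step 3 (dianion formation and acylation). The electron-rich carboxylate dianion may form incompletely, or the amide may be enolised instead of attacked. The fallback sets out from 4 and comes back at 12, using the more acidic ester toluate anion and masking the ketone before the ester is cleaved. Ester 4 is deprotonated with LDA (1.1 equiv, THF, −78 °C) to the lithiated ester methyl 2-(benzyloxy)-6-(lithiomethyl)-4-methoxybenzoate F1. This adds to 7 to give the lithium hemiaminal adduct methyl 2-(benzyloxy)-6-{2-(lithiooxy)-2-[methoxy(methyl)amino]heptyl}-4-methoxybenzoate F2. An NH4Cl quench gives the keto ester methyl 2-(benzyloxy)-4-methoxy-6-(2-oxoheptyl)benzoate F3. Thioketalisation with 11 and BF3·OEt2 gives methyl 2-(benzyloxy)-4-methoxy-6-[(2-pentyl-1,3-dithiolan-2-yl)methyl]benzoate F4. With the ketone masked, base can no longer drive isocoumarin or naphthol formation, so KOH in DMSO/H2O at 100 °C gives potassium 2-(benzyloxy)-4-methoxy-6-[(2-pentyl-1,3-dithiolan-2-yl)methyl]benzoate F5, and acidification delivers 12.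

Step 6 (depside coupling). The di-ortho-substituted acid may couple sluggishly, and the dithiolane sulfur may interfere with the acylium or mixed anhydride under acidic conditions. The fallback sets out from 12 and comes back at 17, replacing in-situ acidic activation by an isolated acyl donor used under basic conditions. Acid 12 is converted with cyanuric fluoride and pyridine (CH2Cl2, −10 °C → rt) into the isolable 2-(benzyloxy)-4-methoxy-6-[(2-pentyl-1,3-dithiolan-2-yl)methyl]benzoyl fluoride F6. This small, hindrance-tolerant electrophile acylates the 4-OH of 15 in the presence of i-Pr2NEt in CH2Cl2 to give 17.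

Step 7 (dethioketalisation). S-methylation of the hindered dithiolane may be slow, and the freed ketone may attack the neighbouring aryl ester on prolonged warming. The fallback sets out from 10 and comes back at 18, using an O,O-ketal that is removed by mild acid instead of sulfur chemistry. Keto acid 10 is trans-ketalised in 2-ethyl-2-methyl-1,3-dioxolane with catalytic TsOH at rt to 2-(benzyloxy)-4-methoxy-6-[(2-pentyl-1,3-dioxolan-2-yl)methyl]benzoic acid F7. Acid-free Steglich coupling (DCC, cat. DMAP, CH2Cl2, 0 °C → rt) with 15 proceeds through the O-acylisourea N,N'-dicyclohexylcarbamimidic anhydride of F7, labelled F8. It gives benzyl 4-{[2-(benzyloxy)-4-methoxy-6-[(2-pentyl-1,3-dioxolan-2-yl)methyl]benzoyl]oxy}-2-hydroxy-6-pentylbenzoate F9. PPTS in acetone/H2O at 40 °C hydrolyses the ketal to 18.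

**Further compounds**
F1 | step 3 | methyl 2-(benzyloxy)-6-(lithiomethyl)-4-methoxybenzoate | COC(=O)c1c(C[Li])cc(OC)cc1OCc1ccccc1
F2 | step 3 | methyl 2-(benzyloxy)-6-{2-(lithiooxy)-2-[methoxy(methyl)amino]heptyl}-4-methoxybenzoate | CCCCCC(O[Li])(Cc1cc(OC)cc(OCc2ccccc2)c1C(=O)OC)N(C)OC
F3 | step 3 | methyl 2-(benzyloxy)-4-methoxy-6-(2-oxoheptyl)benzoate | CCCCCC(=O)Cc1cc(OC)cc(OCc2ccccc2)c1C(=O)OC
F4 | step 3 | methyl 2-(benzyloxy)-4-methoxy-6-[(2-pentyl-1,3-dithiolan-2-yl)methyl]benzoate | CCCCCC1(Cc2cc(OC)cc(OCc3ccccc3)c2C(=O)OC)SCCS1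
F5 | step 3 | potassium 2-(benzyloxy)-4-methoxy-6-[(2-pentyl-1,3-dithiolan-2-yl)methyl]benzoate | CCCCCC1(Cc2cc(OC)cc(OCc3ccccc3)c2C(=O)[O-])SCCS1.[K+]
F6 | step 6 | 2-(benzyloxy)-4-methoxy-6-[(2-pentyl-1,3-dithiolan-2-yl)methyl]benzoyl fluoride | CCCCCC1(Cc2cc(OC)cc(OCc3ccccc3)c2C(F)=O)SCCS1
F7 | step 7 | 2-(benzyloxy)-4-methoxy-6-[(2-pentyl-1,3-dioxolan-2-yl)methyl]benzoic acid | CCCCCC1(Cc2cc(OC)cc(OCc3ccccc3)c2C(=O)O)OCCO1
F8 | step 7 | O-acylisourea of F7 (N,N'-dicyclohexylcarbamimidic anhydride of F7) | CCCCCC1(Cc2cc(OC)cc(OCc3ccccc3)c2C(=O)OC(=NC2CCCCC2)NC2CCCCC2)OCCO1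
F9 | step 7 | benzyl 4-{[2-(benzyloxy)-4-methoxy-6-[(2-pentyl-1,3-dioxolan-2-yl)methyl]benzoyl]oxy}-2-hydroxy-6-pentylbenzoate | CCCCCc1cc(OC(=O)c2c(CC3(CCCCC)OCCO3)cc(OC)cc2OCc2ccccc2)cc(O)c1C(=O)OCc1ccccc1
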